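The constants used here were set for the occasion, and the outcome is calculated.

The vessel is a closed, stirred flask holding a slurry: solid substrate dissolves to starting material, and the dissolved material meets the reagent.

solid substrate 0.38 M; reagent 0.570 M; time 2.5 h

    starting material + reagent → other mono adduct (k1 = 0.0024 M⁻¹ s⁻¹)
    solid substrate ⇌ starting material, rate k2*(cs2 - [starting material]) while solid is left; crystals form when [starting material] > cs2 (cs2 = 0.28 M, k2 = 0.60 s⁻¹)
    reagent + mono adduct → double product (k3 = 0.046 M⁻¹ s⁻¹)
    starting material + reagent → mono adduct (k4 = 0.018 M⁻¹ s⁻¹)
    reagent + other mono adduct → double product (k5 = 0.0063 M⁻¹ s⁻¹)

- given per volume of solution although it is solid: solid substrate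
- at the start none of the solid substrate is in solution
- what has only dissolved of solid substrate counts as not reacted
- run time (flask): 2.5 h

1. part of the solid substrate that has turned into other species by 2.5 h (what has only dissolved does not count)
2. the mono adduct standing at 2.5 h, as a percentage of the solid substrate charged
3. the double product standing at 2.5 h, as a percentage of the solid substrate charged
4. amount of mono adduct if the flask were left three thousand times as long, in percent of the solid substrate charged

I carry one number, the reagent equivalents e: reagent charged per solid substrate charged, 1.50. I build the flask up around it.

With the main step alone, starting material to mono adduct, each substrate takes one reagent. The half-life of starting material by that step at the charged reagent is 1.1 min, far shorter than the 2.5 h allowed. Since e is above one, the substrate turns over completely and 0.500 equivalents of reagent stay unused.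

Now I add dissolution. Its time, 1.67 s, is shorter than that half-life, so I take it as settled: while solid is left, c(starting material) stands at 0.28 M. What has merely dissolved takes no reagent, so the count stays as it was.

Then I add the mono adduct's reaction with reagent, and the count changes. The half-life of mono adduct by this step at the charged reagent, 0.44 min, is short against the 2.5 h allowed, so each substrate can now take two reagents. Two is more than e, which makes the reagent the limiting reagent, and double product can reach 75.0% at most, that is e over two.

The route through the other mono adduct brings no new count: one reagent for a mono adduct, two for the double product. So once reagent is gone, conv plus y_D equals e.

With c(starting material) at 0.28 M, the half-life of reagent by the main step is 2.29 min, far shorter than 2.5 h. I therefore expect that state before the end, with no reacting step left to run, so ever equals y_M. My reckoning goes that far: conv above 75.0%, y_D below it, and their sum e. The split itself I do not reckon.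

The forecast gives 83.6% for conv, 10.3% for y_M, 66.4% for y_D and 10.3% for ever, on the grounds that “the mono adducts, especially the fast-reacting one, take a second equivalent”.

The simulation gives 83.6%, 10.3%, 66.4% and 10.3%, as forecast. This flask is a stopped mixture: reagent stands at 0% of its charge by 1.25 h, starting material remains at 16.4% at 2.50 h, and more time changes nothing. Its conv plus y_D comes to 150%, which is e. The neighbouring flask with 0.34 M of reagent has e of 0.895, below one. It keeps 0% of its reagent and shows conv 57.4% and y_D 32.1%, summing to 89.5%, and its largest share is starting material at 42.6%.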